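**Retrosynthetic overview**
1. The ene-dialdehyde comes from a Δ7-11,12-diester by reduction and Swern oxidation. The homoprenyl arm comes from a Wittig reaction on a C4 propanal arm. The axial 1α-OH comes from oxidising the 1β-alcohol and delivering hydride from the equatorial side.
2. Ring B (C5–C6–C7–C8–C9–C10) is opened at C9–C10. The feature used is that the C10 methyl and C11 on C9 are cis (both β) on ring B. That is the conrotatory (photochemical), not the disrotatory (thermal), outcome for a C10=C5–C6=C7–C8=C9 triene with the methyl inward and the C11 ester outward. α-Face hydrogenation of C5=C6 then gives the trans-decalin.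
3. The (Z)-triene is cut at C5–C6 into a ring-A enol triflate and dimethyl 2-ethynylmaleate (Sonogashira coupling, then semihydrogenation). The maleate comes from syn-hydroalkynylation of dimethyl but-2-ynedioate.
4. Ring A is the carvone ring. The C10 methyl comes from enolate methylation and C1–O from ozonolysis/Baeyer–Villiger oxidation with retention. C4 (quaternary) and C3–Cl are set together by a chloronium-induced semipinacol shift of the chain from C5 to C4.
5. Ring order: ring A (chiral pool) first, ring B second (key step).

Key step: step 13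

Remark: target numbering (C1–C10, C11 on C9, C12 on C8) is used for all intermediates and β is the face of the C10 methyl in the target; the C10 epimer ratio in 3–12 is assumed to be irrelevant because C10 becomes sp2 in 14 (the SMILES show the trans series).

Step 1
Reactants: 1 (R)-carvone
Product: 3 trans-6-methylcarvone [(5R,6S)-2,6-dimethyl-5-(prop-1-en-2-yl)cyclohex-2-en-1-one; future C10 methyl α], via lithium dienolate 2 (not isolated)
Conditions: LiN(i-Pr)2, THF, −78 °C; MeI, −78 → 0 °C
Reagents that add atoms: iodomethane, CI
Why: Kinetic α′-deprotonation and SN2 methylation of the cross-conjugated enolate (enolate alkylation) install the future C10 methyl, mainly anti to the neighbouring isopropenyl group, at a stage where no β-leaving group sits on C1, and the new centre becomes sp2 again in step 8.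

Step 2
Reactants: 3 trans-6-methylcarvone
Product: 5 (5R,6S)-5-acetyl-2,6-dimethylcyclohex-2-en-1-one, via secondary ozonide 4 (not isolated)
Conditions: O3, CH2Cl2, −78 °C (Sudan red end point); Me2S, −78 °C → rt
Reagents that add atoms: ozone, [O-][O+]=O
Why: Ozonolysis with reductive work-up cleaves only the electron-rich 1,1-disubstituted alkene because the enone C=C is deactivated, and the neutral conditions should leave the enolisable C1 and C10 centres unchanged.

Step 3
Reactants: 5 (5R,6S)-5-acetyl-2,6-dimethylcyclohex-2-en-1-one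
Product: 6 (1R,2S)-2,4-dimethyl-3-oxocyclohex-4-en-1-yl acetate (1β-acetoxy enone)
Conditions: mCPBA, Na2HPO4, CH2Cl2, rt
Reagents that add atoms: 3-chloroperbenzoic acid, OOC(=O)c1cccc(Cl)c1
Why: Baeyer–Villiger oxidation of the methyl ketone proceeds by migration of the secondary ring carbon with retention, so C1–O takes the β orientation of the carvone isopropenyl group, while the electron-poor enone is inert to the peracid and the absence of amine base avoids β-elimination of acetate towards the phenol.

Step 4
Reactants: 6 1β-acetoxy enone; 7 (3-bromopropoxy)(tert-butyl)diphenylsilane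
Product: 9 1β-acetoxy-5α-[3-(tert-butyldiphenylsilyloxy)propyl]-4,10α-dimethyl ring-A cyclohex-3-en-5β-ol, via Grignard reagent 8 (not isolated)
Conditions: 7, Mg, THF, rt; LaCl3·2LiCl, then 6, THF, −78 °C; H2O
Reagents that add atoms: none
Why: Lanthanide-assisted Grignard 1,2-addition is faster at the ketone than at the acetate at −78 °C and suppresses enolisation, and axial attack on the α face, anti to the 1β-acetoxy group as in additions to carvone itself, sets C5 with the chain α and the hydroxyl β.

Step 5
Reactants: 9 allylic alcohol acetate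
Product: 10 ring-A 1β,5β-diol (5α chain, C3=C4 alkene, 10α-methyl)
Conditions: K2CO3 (cat.), MeOH, 0 °C → rt
Reagents that add atoms: none
Why: Base-catalysed transesterification removes the acetate, which is safe now that no carbonyl group stands β to C1–O, and it touches no stereocentre.

Step 6
Reactants: 10 ring-A diol
Product: 11 1β-(tert-butyldimethylsilyloxy) tertiary allylic alcohol (5β-OH free)
Conditions: TBSCl, imidazole, DMF, rt
Reagents that add atoms: tert-butyldimethylsilyl chloride, CC(C)(C)[Si](C)(C)Cl
Why: Silylation with TBSCl/imidazole distinguishes the secondary C1 hydroxyl from the hindered tertiary allylic C5 hydroxyl, which must stay free for the next step.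

Step 7
Reactants: 11 tertiary allylic alcohol
Product: 12 ring-A chloroketone (C5 ketone; 3β-Cl; C4 with methyl β and silyloxypropyl chain α; 1β-OTBS; 10α-methyl)
Conditions: N-chlorosuccinimide, MeCN–CH2Cl2, 0 °C → rt, dark
Reagents that add atoms: N-chlorosuccinimide, O=C1CCC(=O)N1Cl
Why: In this halonium-induced semipinacol rearrangement of a tertiary allylic alcohol, Cl+ should add to the β face of C3=C4 (syn to the C5 hydroxyl, opposite the pseudoaxial α chain) and the antiperiplanar C5–CH2 bond then migrates to the α face of C4 as the C5 carbonyl forms, which sets 3β-Cl and the C4 quaternary centre (chain α, methyl β) in one anti addition, whereas the ring bond C5–C10 is not aligned for ring contraction.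

Step 8
Reactants: 12 ring-A chloroketone
Product: 14 ring-A enol triflate (C5–OTf; C5=C10 bearing the C10 methyl; 1β-OTBS; 3β-Cl; 4β-methyl; 4α chain), via potassium enolate 13 (not isolated)
Conditions: KN(SiMe3)2, THF, −78 °C; N-(5-chloro-2-pyridyl)bis(trifluoromethanesulfonimide), −78 → −40 °C
Reagents that add atoms: N-(5-chloro-2-pyridyl)bis(trifluoromethanesulfonimide), FC(F)(F)S(=O)(=O)N(c1ccc(Cl)cn1)S(=O)(=O)C(F)(F)F
Why: Only C10 can be deprotonated because C4 is quaternary, and O-sulfonylation of the enolate (enol triflate formation, as for 2,2,6-trisubstituted cyclohexanones) at −78 °C should outrun E1cB loss of the equatorial 1β-silyloxy group, whose C–O bond is poorly aligned with the enolate π system, the C10 stereocentre being erased here.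

Step 9
Reactants: 15 dimethyl but-2-ynedioate; 16 ethynyltrimethylsilane
Product: 17 dimethyl (Z)-2-[(trimethylsilyl)ethynyl]but-2-enedioate (maleate geometry)
Conditions: Pd(OAc)2 (3 mol %), tris(2,6-dimethoxyphenyl)phosphine (3 mol %), THF, rt
Reagents that add atoms: none
Why: In this palladium-catalysed hydroalkynylation of an acceptor alkyne the alkynylpalladium species adds syn across the ynedioate and protonolysis keeps the geometry, so alkynyl and H are cis, the two esters are cis (maleate) and the future C7 is trans to C11.

Step 10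
Reactants: 17 silylethynyl maleate
Product: 18 dimethyl 2-ethynylmaleate
Conditions: Bu4NF, AcOH, THF, −20 °C; used at once
Reagents that add atoms: none
Why: Fluoride-induced protodesilylation of the alkynylsilane is buffered with AcOH so that no basic nucleophile adds to the electron-poor enyne, and the alkene geometry is not affected.

Step 11
Reactants: 14 ring-A enol triflate; 18 dimethyl 2-ethynylmaleate
Product: 19 dienyne diester (C5 of ring A bonded to C6≡C7–C8(CO2Me)=C9H(CO2Me), maleate geometry)
Conditions: Pd(PPh3)4 (5 mol %), CuI (10 mol %), i-Pr2NEt, DMF, rt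
Reagents that add atoms: none
Why: In this Sonogashira coupling, oxidative addition of zerovalent palladium into hindered 2,6,6-trisubstituted cyclohexenyl triflates and coupling with copper acetylides is well known, a tertiary amine avoids conjugate addition to 18, and the C5–C6 bond is made without touching a stereocentre.

Step 12
Reactants: 19 dienyne diester
Product: 20 (6Z)-triene diester (ring-A (Z)-dienyl maleate, C10=C5–C6=C7–C8=C9; 1β-OTBS; 3β-Cl)
Conditions: H2 (1 atm), Pd/CaCO3 poisoned with Pb(OAc)2, quinoline, EtOAc–hexane, 0 °C, dark; filtered cold and used at once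
Reagents that add atoms: none
Why: Semihydrogenation on lead-poisoned palladium delivers H2 syn to the alkyne and gives the (Z)-C6=C7 alkene, the tetrasubstituted ring alkene and the trisubstituted maleate being much slower, as in the dienyne-to-(Z)-triene reductions of seco-steroid trienes, and cold, dark handling prevents a thermal [1,7]-hydrogen shift.

Step 13
Reactants: 20 (6Z)-triene diester
Product: 21 bicyclic 5,7-diene 11,12-dimethyl ester (10β-methyl; 9β-CO2Me and 9α-H; 1β-OTBS; 3β-Cl; 4β-methyl; 4α chain)
Conditions: hν 365 nm (LED), degassed Et2O (2 mM), −30 °C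
Reagents that add atoms: none
Why: Excitation of the s-cis,Z,s-cis conformer of 20 triggers a concerted conrotatory 6π electrocyclisation that forms the C9–C10 σ bond and closes six-membered ring B (C5–C6–C7–C8–C9–C10) as the C5=C6–C7=C8 cyclohexadiene, the closest known reaction type being the photochemical closure of crowded (Z)-hexatrienes fused to a cyclohexene, as in the previtamin D/provitamin D pair. C9 follows from orbital symmetry: on C10 the methyl is the inward group (C1 is tied back in ring A), on C9 the ester C11 is the outward group of the maleate, and conrotation brings one inward and one outward group onto the same face, so methyl and C11 end up cis. C10 follows from the sense of the helix (torquoselectivity): in the half-chair with 3β-Cl equatorial the pseudoequatorial C4 chain lies just below the ring plane next to H6 and the 1β-silyloxy group lies above the plane next to the C10 methyl, so the arm should coil under the α face, C9 should bond to C10 from below and the methyl is pushed up. Because excited rotamers do not interconvert, this ground-state bias is what the product should express. The step also needs a favourable photostationary state: λmax of the twisted triene need not lie beyond that of dienoate 21, but its broad band should tail further to the red than the sharper edge of the rigid diene, so red-edge light excites 20 and its (6E) isomer, which feeds back into 20, while 21 stays nearly transparent. The low temperature suppresses the antarafacial [1,7]-hydrogen shift from the C10 methyl and the thermal disrotatory closure that would give the trans isomer.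

Step 14
Reactants: 21 5,7-diene diester
Product: 22 Δ7-11,12-dimethyl ester with 5α-H (trans-decalin)
Conditions: H2 (1 atm), Pd/C, EtOAc, rt, stopped after one equivalent
Reagents that add atoms: none
Why: Heterogeneous hydrogenation adds H2 syn to the α face of C5=C6, the β face being covered by the axial C4 and C10 methyl groups, and stops at the ester-conjugated trisubstituted C7=C8 bond, the selectivity known for ring-B 5,7-dienes of steroids and drimanes, which sets 5α-H and leaves the alkyl chloride intact.

Step 15
Reactants: 22 Δ7 diester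
Product: 23 Δ7-11,12-diol (1β-OTBS and side-chain OTBDPS retained)
Conditions: i-Bu2AlH, CH2Cl2, −78 → 0 °C; aq. potassium sodium tartrate
Reagents that add atoms: none
Why: Hydride reduction of both esters proceeds without base, so C9 is not epimerised, and it removes the C11 ester before C1–OH is freed, which would otherwise lactonise onto C11 across the peri positions.

Step 16
Reactants: 23 11,12-diol
Product: 24 11,12-bis(pivalate)
Conditions: pivaloyl chloride, pyridine, DMAP, CH2Cl2, 0 → 40 °C
Reagents that add atoms: pivaloyl chloride, CC(C)(C)C(=O)Cl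
Why: Acylation masks both primary alcohols as hindered esters that should survive fluoride, ylide, periodinane and borohydride in steps 17–21.

Step 17
Reactants: 24 bis(pivalate)
Product: 25 1β-hydroxy bis(pivalate) with a free 3-hydroxypropyl arm on C4
Conditions: Bu4NF, AcOH, THF, rt → 45 °C
Reagents that add atoms: none
Why: Fluoride-mediated desilylation removes the primary TBDPS and the hindered secondary TBS ether together, and the AcOH buffer keeps the C1 oxygen protonated so that neither acyl migration nor a Grob-type fragmentation towards the antiperiplanar C3–Cl bond can start.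

Step 18
Reactants: 25 diol
Product: 26 C4 propanal-arm aldehyde (1β-OH free)
Conditions: TEMPO (cat.), PhI(OAc)2, CH2Cl2, rt
Reagents that add atoms: none
Why: Oxoammonium (TEMPO) oxidation is selective for the unhindered primary alcohol, the 1β-alcohol next to quaternary C10 being too hindered to react.

Step 19
Reactants: 26 aldehyde
Product: 27 4α-homoprenyl 1β-alcohol bis(pivalate)
Conditions: i-PrPPh3I, n-BuLi, THF, 0 °C; 26, −78 → 0 °C
Reagents that add atoms: isopropyltriphenylphosphonium iodide, CC(C)[P+](c1ccccc1)(c1ccccc1)c1ccccc1.[I-]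
Why: Wittig olefination with the non-stabilised isopropylidene ylide turns the aldehyde into the trisubstituted homoprenyl alkene (no E/Z issue), one extra equivalent of ylide covers the free hydroxyl, and no acidic C9–H next to an ester is left at this stage.

Step 20
Reactants: 27 1β-alcohol
Product: 28 1-ketone (β-chloro ketone)
Conditions: Dess–Martin periodinane, CH2Cl2, 0 °C → rt
Reagents that add atoms: none
Why: Dess–Martin oxidation runs under neutral to weakly acidic conditions, which is needed because the product is a β-chloro ketone that would lose HCl with amine bases.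

Step 21
Reactants: 28 1-ketone
Product: 29 1α-alcohol (axial) bis(pivalate)
Conditions: LiBH(s-Bu)3, THF, −78 °C; H2O
Reagents that add atoms: none
Why: For this bulky borohydride the axial approach from the α face is blocked by the three syn-axial hydrogens on C3, C5 and C9, so hydride should arrive from the equatorial β side and give the axial 1α-alcohol, as with 4,4-dimethyl-3-oxo terpenoids that give the axial alcohols with this reagent, while the low temperature and the equatorial C3–Cl bond disfavour enolisation and E1cB loss of chloride.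

Step 22
Reactants: 29 1α-alcohol
Product: 30 1α-triethylsilyl ether
Conditions: TESOTf, 2,6-lutidine, CH2Cl2, −78 → 0 °C
Reagents that add atoms: triethylsilyl trifluoromethanesulfonate, CC[Si](CC)(CC)OS(=O)(=O)C(F)(F)F
Why: Silylation with the reactive triflate protects the hindered axial hydroxyl so that only C11 and C12 are oxidised in step 24.

Step 23
Reactants: 30 TES ether bis(pivalate)
Product: 31 1α-OTES 11,12-diol
Conditions: i-Bu2AlH, CH2Cl2, −78 °C; aq. potassium sodium tartrate
Reagents that add atoms: none
Why: Reductive ester cleavage frees both primary alcohols under non-basic conditions and leaves the TES ether, the chloride and both alkenes untouched.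

Step 24
Reactants: 31 11,12-diol
Product: 33 1α-OTES ene-dialdehyde, via bis(alkoxysulfonium) salt 32 (not isolated)
Conditions: (COCl)2, DMSO, CH2Cl2, −78 °C; 31; Et3N, −78 → −30 °C
Reagents that add atoms: none
Why: Swern oxidation activates both hydroxyls before base is added, which avoids the lactol/lactone pathway of 1,4-diols, and at low temperature it should give the ene-dialdehyde without epimerising C9, as known for drim-7-ene-11,12-diols.

Step 25
Reactants: 33 TES-protected dialdehyde
Product: 34 target CNP0155449.1
Conditions: HF·pyridine, pyridine, THF, 0 °C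
Reagents that add atoms: none
Why: Buffered HF cleaves the TES ether under mildly acidic conditions, which avoids base-induced epimerisation of the C9 aldehyde and leaves the 1,3-chlorohydrin intact.

**Compound list**
1 | (R)-carvone | CC(=C)[C@@H]1CC=C(C)C(=O)C1 | starting material
2 | lithium cross-conjugated dienolate of carvone | CC(=C)[C@@H]1CC=C(C)C([O-])=C1.[Li+] | intermediate
3 | trans-6-methylcarvone, (5R,6S) | CC(=C)[C@@H]1CC=C(C)C(=O)[C@H]1C | intermediate
4 | secondary ozonide of 3 (epimers at the trioxolane carbon) | CC1(OCOO1)[C@@H]2CC=C(C)C(=O)[C@H]2C | intermediate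
5 | (5R,6S)-5-acetyl-2,6-dimethylcyclohex-2-en-1-one | CC(=O)[C@@H]1CC=C(C)C(=O)[C@H]1C | intermediate
6 | (1R,2S)-2,4-dimethyl-3-oxocyclohex-4-en-1-yl acetate | CC(=O)O[C@@H]1CC=C(C)C(=O)[C@H]1C | intermediate
7 | (3-bromopropoxy)(tert-butyl)diphenylsilane | CC(C)(C)[Si](OCCCBr)(c1ccccc1)c1ccccc1 | starting material
8 | 3-(tert-butyldiphenylsilyloxy)propylmagnesium bromide | CC(C)(C)[Si](OCCC[Mg]Br)(c1ccccc1)c1ccccc1 | intermediate
9 | tertiary allylic alcohol, 1β-OAc, 5β-OH, 5α chain, 10α-Me | CC(C)(C)[Si](c1ccccc1)(c1ccccc1)OCCC[C@]2(O)C(C)=CC[C@@H](OC(C)=O)[C@@H]2C | intermediate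
10 | ring-A 1β,5β-diol | CC(C)(C)[Si](c1ccccc1)(c1ccccc1)OCCC[C@]2(O)C(C)=CC[C@@H](O)[C@@H]2C | intermediate
11 | 1β-OTBS tertiary allylic alcohol | CC(C)(C)[Si](c1ccccc1)(c1ccccc1)OCCC[C@]2(O)C(C)=CC[C@@H](O[Si](C)(C)C(C)(C)C)[C@@H]2C | intermediate
12 | ring-A chloroketone (3β-Cl, 4β-Me, 4α chain, 1β-OTBS, 10α-Me) | CC(C)(C)[Si](c1ccccc1)(c1ccccc1)OCCC[C@]2(C)[C@@H](Cl)C[C@@H](O[Si](C)(C)C(C)(C)C)[C@H](C)C2=O | intermediate
13 | potassium enolate of 12 | CC(C)(C)[Si](c1ccccc1)(c1ccccc1)OCCC[C@]2(C)[C@@H](Cl)C[C@@H](O[Si](C)(C)C(C)(C)C)C(C)=C2[O-].[K+] | intermediate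
14 | ring-A enol triflate | CC(C)(C)[Si](c1ccccc1)(c1ccccc1)OCCC[C@]2(C)[C@@H](Cl)C[C@@H](O[Si](C)(C)C(C)(C)C)C(C)=C2OS(=O)(=O)C(F)(F)F | intermediate
15 | dimethyl but-2-ynedioate | COC(=O)C#CC(=O)OC | starting material
16 | ethynyltrimethylsilane | C[Si](C)(C)C#C | starting material
17 | dimethyl (Z)-2-[(trimethylsilyl)ethynyl]but-2-enedioate | C[Si](C)(C)C#C/C(C(=O)OC)=C/C(=O)OC | intermediate
18 | dimethyl 2-ethynylmaleate | C#C/C(C(=O)OC)=C/C(=O)OC | intermediate
19 | dienyne diester | CC(C)(C)[Si](c1ccccc1)(c1ccccc1)OCCC[C@]2(C)[C@@H](Cl)C[C@@H](O[Si](C)(C)C(C)(C)C)C(C)=C2C#C/C(C(=O)OC)=C/C(=O)OC | intermediate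
20 | (6Z)-triene diester, precursor of the key step | CC(C)(C)[Si](c1ccccc1)(c1ccccc1)OCCC[C@]2(C)[C@@H](Cl)C[C@@H](O[Si](C)(C)C(C)(C)C)C(C)=C2/C=C\C(C(=O)OC)=C\C(=O)OC | intermediate
21 | bicyclic 5,7-diene 11,12-diester, product of the key step | CC(C)(C)[Si](c1ccccc1)(c1ccccc1)OCCC[C@]1(C)[C@@H](Cl)C[C@@H](O[Si](C)(C)C(C)(C)C)[C@]2(C)[C@@H](C(=O)OC)C(C(=O)OC)=CC=C12 | intermediate
22 | Δ7 diester, 5α-H | CC(C)(C)[Si](c1ccccc1)(c1ccccc1)OCCC[C@]1(C)[C@@H](Cl)C[C@@H](O[Si](C)(C)C(C)(C)C)[C@]2(C)[C@@H](C(=O)OC)C(C(=O)OC)=CC[C@@H]12 | intermediate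
23 | Δ7-11,12-diol | CC(C)(C)[Si](c1ccccc1)(c1ccccc1)OCCC[C@]1(C)[C@@H](Cl)C[C@@H](O[Si](C)(C)C(C)(C)C)[C@]2(C)[C@@H](CO)C(CO)=CC[C@@H]12 | intermediate
24 | 11,12-bis(pivalate) | CC(C)(C)[Si](c1ccccc1)(c1ccccc1)OCCC[C@]1(C)[C@@H](Cl)C[C@@H](O[Si](C)(C)C(C)(C)C)[C@]2(C)[C@@H](COC(=O)C(C)(C)C)C(COC(=O)C(C)(C)C)=CC[C@@H]12 | intermediate
25 | 1β-ol with 3-hydroxypropyl arm, bis(pivalate) | OCCC[C@]1(C)[C@@H](Cl)C[C@@H](O)[C@]2(C)[C@@H](COC(=O)C(C)(C)C)C(COC(=O)C(C)(C)C)=CC[C@@H]12 | intermediate
26 | propanal-arm aldehyde, 1β-ol | O=CCC[C@]1(C)[C@@H](Cl)C[C@@H](O)[C@]2(C)[C@@H](COC(=O)C(C)(C)C)C(COC(=O)C(C)(C)C)=CC[C@@H]12 | intermediate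
27 | homoprenyl 1β-alcohol bis(pivalate) | CC(C)=CCC[C@]1(C)[C@@H](Cl)C[C@@H](O)[C@]2(C)[C@@H](COC(=O)C(C)(C)C)C(COC(=O)C(C)(C)C)=CC[C@@H]12 | intermediate
28 | 1-ketone bis(pivalate) | CC(C)=CCC[C@]1(C)[C@@H](Cl)CC(=O)[C@]2(C)[C@@H](COC(=O)C(C)(C)C)C(COC(=O)C(C)(C)C)=CC[C@@H]12 | intermediate
29 | 1α-alcohol bis(pivalate) | CC(C)=CCC[C@]1(C)[C@@H](Cl)C[C@H](O)[C@]2(C)[C@@H](COC(=O)C(C)(C)C)C(COC(=O)C(C)(C)C)=CC[C@@H]12 | intermediate
30 | 1α-OTES bis(pivalate) | CC(C)=CCC[C@]1(C)[C@@H](Cl)C[C@H](O[Si](CC)(CC)CC)[C@]2(C)[C@@H](COC(=O)C(C)(C)C)C(COC(=O)C(C)(C)C)=CC[C@@H]12 | intermediate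
31 | 1α-OTES 11,12-diol | CC(C)=CCC[C@]1(C)[C@@H](Cl)C[C@H](O[Si](CC)(CC)CC)[C@]2(C)[C@@H](CO)C(CO)=CC[C@@H]12 | intermediate
32 | bis(dimethylalkoxysulfonium) dichloride of 31 | CC(C)=CCC[C@]1(C)[C@@H](Cl)C[C@H](O[Si](CC)(CC)CC)[C@]2(C)[C@@H](CO[S+](C)C)C(CO[S+](C)C)=CC[C@@H]12.[Cl-].[Cl-] | intermediate
33 | 1α-OTES ene-dialdehyde | CC(C)=CCC[C@]1(C)[C@@H](Cl)C[C@H](O[Si](CC)(CC)CC)[C@]2(C)[C@@H](C=O)C(C=O)=CC[C@@H]12 | intermediate
34 | CNP0155449.1 | CC(C)=CCC[C@]1(C)[C@@H](Cl)C[C@H](O)[C@]2(C)[C@@H](C=O)C(C=O)=CC[C@@H]12 | target

Total step count: 25. Longest linear sequence: 23 (steps 1–8 and 11–25; steps 9 and 10 form the side branch).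

**Steps most likely to fail**

1. Step 13 (key step).
   - What may go wrong: 21 may reopen under the lamp, so that a photostationary mixture rich in triene results. Excited-state E/Z isomerisation at C8=C9 would leak into the C9 epimer. The helical bias may be too small (poor torquoselectivity). The [1,7]-hydrogen shift from the C10 methyl may compete.
   - Fallback (thermal cycloaddition in place of electrocyclisation): it sets out from 14. Stille coupling with tributyl(vinyl)stannane (Pd(PPh3)4, LiCl, THF, reflux) gives the 5-vinyl ring-A diene F1. A Diels–Alder reaction of F1 with 15 (toluene, 110 °C), with the dienophile reaching C10 from the α face for the same steric reasons, gives the 5,8-diene 11,12-diester F2. DBU (THF, reflux) moves C8=C9 into conjugation by deprotonation at C7 and protonation of C9 from the α face, and the route is rejoined at 21.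

2. Step 7.
   - What may go wrong: proton loss from the C4 methyl after chlorenium transfer (ene-type allylic chlorination), attack of Cl+ on the α face (which cannot lead to migration), or ionisation of the tertiary allylic alcohol.
   - Fallback (oxygen electrophile first, chloride afterwards): it sets out from 11. Hydroxyl-directed epoxidation (VO(acac)2, t-BuOOH, CH2Cl2) gives the 3β,4β-epoxy alcohol F3. ZnBr2 in CH2Cl2 triggers the semipinacol rearrangement of the α-hydroxy epoxide with the same antiperiplanar chain shift and gives the 3β-hydroxy ketone F4. SOCl2 converts F4 into the C3 chlorosulfite F5. This collapses with catalytic TiCl4 by front-side chloride delivery (retention), and the route is rejoined at 12.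

3. Step 21.
   - What may go wrong: hydride may be delivered from the α face, because the β side is flanked by the C10 methyl and the C11 pivalate arm (poor facial selectivity, regenerating the 1β-alcohol). The reduction may be very slow. Enolisation followed by loss of HCl is also possible.
   - Fallback (SN2 inversion instead of redox): it sets out from 27. A Mitsunobu reaction with 4-nitrobenzoic acid (PPh3, DIAD, toluene, rt → 60 °C) gives the 1α-(4-nitrobenzoate) F6; the carboxylate enters from the open α face, as in the inversion of 17β-hydroxy steroids next to an angular methyl group. K2CO3 in MeOH cleaves the activated benzoate faster than the pivalates, and the route is rejoined at 29, so steps 20 and 21 are skipped.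

**Further compounds**
F1 | step 13 | 5-vinyl ring-A diene | CC(C)(C)[Si](c1ccccc1)(c1ccccc1)OCCC[C@]2(C)[C@@H](Cl)C[C@@H](O[Si](C)(C)C(C)(C)C)C(C)=C2C=C
F2 | step 13 | 5,8-diene 11,12-diester | CC(C)(C)[Si](c1ccccc1)(c1ccccc1)OCCC[C@]1(C)[C@@H](Cl)C[C@@H](O[Si](C)(C)C(C)(C)C)[C@]2(C)C(C(=O)OC)=C(C(=O)OC)CC=C12
F3 | step 7 | 3β,4β-epoxy alcohol | CC(C)(C)[Si](c1ccccc1)(c1ccccc1)OCCC[C@]2(O)[C@@]3(C)O[C@H]3C[C@@H](O[Si](C)(C)C(C)(C)C)[C@@H]2C
F4 | step 7 | 3β-hydroxy ketone | CC(C)(C)[Si](c1ccccc1)(c1ccccc1)OCCC[C@]2(C)[C@@H](O)C[C@@H](O[Si](C)(C)C(C)(C)C)[C@H](C)C2=O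
F5 | step 7 | C3 chlorosulfite | CC(C)(C)[Si](c1ccccc1)(c1ccccc1)OCCC[C@]2(C)[C@@H](OS(=O)Cl)C[C@@H](O[Si](C)(C)C(C)(C)C)[C@H](C)C2=O
F6 | step 21 | 1α-(4-nitrobenzoate) | CC(C)=CCC[C@]1(C)[C@@H](Cl)C[C@H](OC(=O)c3ccc(cc3)[N+](=O)[O-])[C@]2(C)[C@@H](COC(=O)C(C)(C)C)C(COC(=O)C(C)(C)C)=CC[C@@H]12
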